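The teal flask ended with target at 75.6 % of its charge, but the grey flask, at the same partner charge, held 3.5 % after 8.00 min. The next charge depends on that contrast.

| setting | teal | grey | larch | elm | birch |
|---|---|---|---|---|---|
| solid substrate | 0.043 M | 0.35 M | 0.030 M | 0.10 M | 0.30 M |
| partner | 0.45 M | 0.45 M | 0.450 M | 0.450 M | 0.450 M |
| remark | run made earlier | run made earlier |  |  |  |
| time |  |  | 8.0 min | 8.0 min | 8.0 min |

| run | time / min | target / % | solid substrate / % |
|---|---|---|---|
| teal | 0.667 | 14.7 | 75.9 |
| teal | 2.00 | 45.0 | 34.0 |
| teal | 4.00 | 74.1 | 0 |
| teal | 6.00 | 74.3 | 0 |
| teal | 8.00 | 75.6 | 0 |
| grey | 0.667 | 2.3 | 96.8 |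
| grey | 1.33 | 2.2 | 93.3 |
| grey | 2.50 | 1.7 | 87.0 |
| grey | 4.00 | 3.0 | 76.7 |
| grey | 8.00 | 3.5 | 52.2 |

(readings scatter by 1 percentage point)

- a species is counted by the solid substrate in it: one side product A or side product B counts as two
- given per volume of solution although it is solid: solid substrate
- what may be going on: solid substrate <-> dissolved substrate; dissolved substrate + partner -> target; dissolved substrate + target -> side product A; solid substrate + target -> side product B
- at the start none of the solid substrate is in solution
- "hardly changes" means that all values lie within two and a half points (for a concentration: within two and a half percent of the largest)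

- [target] at the end for larch, elm, birch, in this order
- how the row runs (rises, then falls / rises all the way / hardly changes / falls all the way / falls, then rises)

Let T be [target] and S be [solid substrate]. Between its first two readings, the teal flask gains target at

m = 0.00977 M min⁻¹.

In the grey flask, solid falls at

L = 0.0213 M min⁻¹,

which is twice m, while the grey target readings stay between 1.7 % and 3.5 %. So each target made in grey appears to carry one more solid into side product B. The last two grey readings give

Π = 0.00253 M^2.

This Π, the standing product T·S at which the making of target and its loss to side product B balance while solid stands (a steady state for target), is a rough reading, since each target reading of about 3.0 % carries 1 percentage point of scatter.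

For birch, this reckoning takes the grey rate L:

S = 0.130 M, so T = Π/S = 0.0195 M.

Larch at the teal yield gives 0.0227 M, so the birch charge buys less target. At L, the elm charge clears in 4.70 min, before the 8.0 min are over, so Π no longer holds its target down at the end. Target made at m over that elm time comes to 0.0459 M before losses, more than the larch figure. The charge to keep is elm, and the thing to watch is whether its solid has gone by the end.

The forecast gives 0.023 M, 0.04 M and 0.014 M, a row that rises, then falls, with birch as “target stays suppressed at about 0.014 M”. That birch value lies below the 0.0195 M reckoned here.

The flasks give 0.0250 M, 0.0464 M and 0.0176 M: the row rises, then falls.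

    solid substrate ⇌ dissolved substrate, rate k1*(cs1 - [dissolved substrate]) while solid is left; crystals form when [dissolved substrate] > cs1 (solubility = 8.80 mM, k = 0.0410 s⁻¹)
    dissolved substrate + partner → target (k = 0.127 M⁻¹ s⁻¹)
    dissolved substrate + target → side product A (k = 0.275 M⁻¹ s⁻¹)
    solid substrate + target → side product B (k = 0.0582 M⁻¹ s⁻¹)

In birch at 8.00 min, with 44.1 % of the solid still standing, T·S is 0.00233 M^2, against Π = 0.00253 M^2. In elm at 4.00 min, T·S is 0.00100 M^2, below Π, and in larch at 1.04 min, target is made 10.6 times faster than it is used up, with 83.4 % of the larch charge standing as target at 8.00 min.

The earlier runs and the new flask stem from a simulated flask for substances that don't exist; scatter was added.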